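**Retrosynthetic overview**
1. Rings A and B are bought. Ring C is the only ring made, and it is closed last. The O1–C2 bond forms by 1,6-addition of the ring-A phenol to a ring-B para-quinone methide, the species presumed to link the co-occurring 1,3-diarylpropanes and flavans in the plant. A chiral phosphoric acid generates it from the benzylic alcohol and sets C2 as S.
2. The benzylic alcohol comes from the aryl ketone (NaBH4). The ketone level at C2 is kept until all heating is finished.
3. All three C5 side chains come from one thermal triple aromatic Claisen shift: 7-O-prenyl gives 6-(1,1-dimethylallyl), and 3'-O- and 4'-O-(1,1-dimethylallyl) give 2'- and 5'-prenyl. These ethers are also the only phenol protection.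
4. The C6–C3–C6 skeleton comes from a Claisen–Schmidt condensation of a ring-B acetophenone with a ring-A salicylaldehyde, followed by conjugate reduction.
5. Starting materials: 3,4-dihydroxyacetophenone, 2,4-dihydroxybenzaldehyde, prenyl bromide, 2-methylbut-3-en-2-ol and di-tert-butyl dicarbonate.

Assumption: the SMILES is read as the (2S)-flavan. The sense of induction of the acid cannot be known in advance, so the (R)-acid is written; the equally available (S)-acid is used if the first run gives 2R.

**Step 1**
Reactants: 1 2-methylbut-3-en-2-ol; 2 di-tert-butyl dicarbonate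
Product: 4 tert-butyl (2-methylbut-3-en-2-yl) carbonate, via lithium 2-methylbut-3-en-2-olate 3 (not isolated)
Conditions: n-BuLi (1.05 equiv), THF, −78 to 0 °C; then 2 (1.05 equiv), 0 °C to rt; H2O quench
Reagents that add atoms: di-tert-butyl dicarbonate (2), CC(C)(C)OC(=O)OC(=O)OC(C)(C)C; n-butyllithium, [Li]CCCC (supplies the lithium of 3 only)
Why: Alkoxide acylation (mixed carbonate formation): the hindered tertiary allylic alcohol is first turned into its lithium alkoxide 3, which attacks one carbonyl of 2 and expels tert-butyl carbonate (then CO2 and tert-butoxide), so the carbonate forms without allylic transposition and no stereocenter is involved.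

**Step 2**
Reactants: 5 1-(3,4-dihydroxyphenyl)ethanone; 4 tert-butyl (2-methylbut-3-en-2-yl) carbonate
Product: 7 1-[3,4-bis(2-methylbut-3-en-2-yloxy)phenyl]ethanone, via 4-O-monoether 6 (not isolated)
Conditions: 4 (2.4 equiv), Pd(PPh3)4 (5 mol %), THF, 0–5 °C, Ar, 16 h
Reagents that add atoms: tert-butyl (2-methylbut-3-en-2-yl) carbonate (4), C=CC(C)(C)OC(=O)OC(C)(C)C
Why: Decarboxylative Tsuji–Trost O-allylation: zerovalent palladium ionises 4 to the 1,1-dimethyl-π-allyl complex, CO2 and tert-butoxide, the tert-butoxide deprotonates the phenol, and at 0–5 °C the phenoxide attacks the more substituted allyl terminus under kinetic control (the more acidic 4-OH first, giving 6, then the 3-OH), a reaction type known to work on both oxygens of catechols, while the limited excess of 4 keeps the methyl ketone from being C-allylated.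

**Step 3**
Reactants: 8 2,4-dihydroxybenzaldehyde; 9 1-bromo-3-methylbut-2-ene (prenyl bromide)
Product: 10 2-hydroxy-4-(3-methylbut-2-enyloxy)benzaldehyde
Conditions: 9 (1.05 equiv), K2CO3 (1.1 equiv), acetone, 45 °C, 6 h
Reagents that add atoms: prenyl bromide (9), CC(C)=CCBr
Why: Williamson ether synthesis: the 2-OH is locked in a hydrogen bond to the aldehyde and is the weaker acid, so one equivalent of base and bromide alkylates the 4-OH only, and SN2 attack at the primary carbon keeps the prenyl group linear.

**Step 4**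
Reactants: 7 1-[3,4-bis(2-methylbut-3-en-2-yloxy)phenyl]ethanone; 10 2-hydroxy-4-(3-methylbut-2-enyloxy)benzaldehyde
Product: 12 (E)-1-[3,4-bis(2-methylbut-3-en-2-yloxy)phenyl]-3-[2-hydroxy-4-(3-methylbut-2-enyloxy)phenyl]prop-2-en-1-one, via aldol adduct 11 (not isolated)
Conditions: KOH (50 % aq, 5 equiv), EtOH, rt, 40 h; AcOH to pH 7 at 0 °C
Reagents that add atoms: none
Why: Claisen–Schmidt condensation: the enolate of 7 adds to the aldehyde of 10 to give 11, E1cB loss of hydroxide gives the conjugated enone as the thermodynamically favoured E isomer, and the three allyl-type ethers are inert to hydroxide and serve as the only phenol protection.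

**Step 5**
Reactants: 12 the (E)-enone
Product: 13 1-[3,4-bis(2-methylbut-3-en-2-yloxy)phenyl]-3-[2-hydroxy-4-(3-methylbut-2-enyloxy)phenyl]propan-1-one
Conditions: Cu(OAc)2·H2O (3 mol %), 1,2-bis(diphenylphosphino)benzene (3 mol %), (EtO)2MeSiH (2.2 equiv), t-BuOH (2.2 equiv), toluene, rt, 3 h; aq NH4Cl
Reagents that add atoms: none
Why: Copper hydride conjugate reduction (Stryker type): the phosphine-ligated copper hydride adds hydride only to the β-carbon of the enone, tert-butanol protonates the copper enolate, and unactivated alkenes, allyl aryl ethers and (with the silane kept near two equivalents) the aryl ketone are left alone.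

**Step 6**
Reactants: 13 the saturated tris-ether ketone
Product: 16 1-[3,4-dihydroxy-2,5-bis(3-methylbut-2-enyl)phenyl]-3-[2,4-dihydroxy-5-(2-methylbut-3-en-2-yl)phenyl]propan-1-one, via mono-rearranged ketone 14 (not isolated), via ring-B-rearranged ketone 15 (not isolated)
Conditions: degassed EtOH/H2O 4:1, sealed tube, Ar, 100 °C, 3 h, then 140 °C, 36 h
Reagents that add atoms: none
Why: Three water-accelerated aromatic Claisen [3,3] rearrangements, each with allyl inversion: the two tertiary ring-B ethers deliver their unhindered CH2 termini to the only free ortho carbons (C5' first, then C2', as allyl ethers of vanillin and isovanillin do) to give linear prenyl groups, the ring-A prenyl ether delivers its CMe2 terminus to the less hindered ortho carbon para to the 2-OH (as in 2-oxygenated 4-prenyloxy aryl systems) to give the 1,1-dimethylallyl group, and the ketone at C2 prevents premature thermal quinone methide formation.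

**Step 7**
Reactants: 16 the tetraphenol ketone
Product: 17 rac-4-{3-[3,4-dihydroxy-2,5-bis(3-methylbut-2-enyl)phenyl]-3-hydroxypropyl}-6-(2-methylbut-3-en-2-yl)benzene-1,3-diol
Conditions: NaBH4 (3 equiv), MeOH/THF 1:1, 0 °C to rt; pH 7 phosphate buffer, short Et3N-deactivated silica plug, stored cold
Reagents that add atoms: none
Why: Borohydride 1,2-reduction: the aryl ketone is the only reducible group, the new carbinol center is made racemic on purpose because it is erased in the next step, and the neutral work-up keeps the acid-labile 4-hydroxybenzyl alcohol intact.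

**Step 8**
Reactants: 17 the racemic benzylic alcohol
Product: 19 (2S)-2-[3,4-dihydroxy-2,5-bis(3-methylbut-2-enyl)phenyl]-6-(2-methylbut-3-en-2-yl)chroman-7-ol, via para-quinone methide 18 (not isolated)
Conditions: (R)-3,3'-bis(2,4,6-triisopropylphenyl)-1,1'-binaphthyl-2,2'-diyl hydrogen phosphate (10 mol %), 5 Å MS, toluene (0.02 M), 0 °C, Ar, 24 h
Reagents that add atoms: none
Why: Proposed new method: the acid protonates the benzylic hydroxyl of 17 while its phosphoryl oxygen holds the 4'-OH, water leaves far more easily than any prenyl alkene is protonated by so weak an acid, the resulting 2-hydroxy-para-quinone methide 18 stays bound in the chiral pocket through a two-point contact (3'-OH and C4'=O), and the ring-A 2-OH, activated by the phosphate as a general base, adds 1,6 to one face of the exocyclic carbon to close ring C and set C2 as S, the closest known reaction types being chiral-phosphoric-acid-catalysed asymmetric 1,6-conjugate addition to para-quinone methides formed in situ from 4-hydroxybenzyl alcohols and the dehydrative asymmetric closure of phenol-tethered allylic alcohols to 2H-chromenes.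

**Compound list**
1 | 2-methylbut-3-en-2-ol | CC(C)(O)C=C | starting material
2 | di-tert-butyl dicarbonate | CC(C)(C)OC(=O)OC(=O)OC(C)(C)C | starting material
3 | lithium 2-methylbut-3-en-2-olate | [Li+].[O-]C(C)(C)C=C | intermediate
4 | tert-butyl (2-methylbut-3-en-2-yl) carbonate | C=CC(C)(C)OC(=O)OC(C)(C)C | intermediate
5 | 1-(3,4-dihydroxyphenyl)ethanone | CC(=O)c1ccc(O)c(O)c1 | starting material
6 | 1-[3-hydroxy-4-(2-methylbut-3-en-2-yloxy)phenyl]ethanone (4-O-monoether) | CC(=O)c1ccc(OC(C)(C)C=C)c(O)c1 | intermediate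
7 | 1-[3,4-bis(2-methylbut-3-en-2-yloxy)phenyl]ethanone | CC(=O)c1ccc(OC(C)(C)C=C)c(OC(C)(C)C=C)c1 | intermediate
8 | 2,4-dihydroxybenzaldehyde | O=Cc1ccc(O)cc1O | starting material
9 | 1-bromo-3-methylbut-2-ene (prenyl bromide) | CC(C)=CCBr | starting material
10 | 2-hydroxy-4-(3-methylbut-2-enyloxy)benzaldehyde | O=Cc1ccc(OCC=C(C)C)cc1O | intermediate
11 | 1-[3,4-bis(2-methylbut-3-en-2-yloxy)phenyl]-3-hydroxy-3-[2-hydroxy-4-(3-methylbut-2-enyloxy)phenyl]propan-1-one (aldol adduct, racemic) | O=C(CC(O)c1ccc(OCC=C(C)C)cc1O)c1ccc(OC(C)(C)C=C)c(OC(C)(C)C=C)c1 | intermediate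
12 | (E)-1-[3,4-bis(2-methylbut-3-en-2-yloxy)phenyl]-3-[2-hydroxy-4-(3-methylbut-2-enyloxy)phenyl]prop-2-en-1-one | O=C(/C=C/c1ccc(OCC=C(C)C)cc1O)c1ccc(OC(C)(C)C=C)c(OC(C)(C)C=C)c1 | intermediate
13 | 1-[3,4-bis(2-methylbut-3-en-2-yloxy)phenyl]-3-[2-hydroxy-4-(3-methylbut-2-enyloxy)phenyl]propan-1-one | O=C(CCc1ccc(OCC=C(C)C)cc1O)c1ccc(OC(C)(C)C=C)c(OC(C)(C)C=C)c1 | intermediate
14 | 1-[4-hydroxy-3-(2-methylbut-3-en-2-yloxy)-5-(3-methylbut-2-enyl)phenyl]-3-[2-hydroxy-4-(3-methylbut-2-enyloxy)phenyl]propan-1-one (mono-rearranged ketone) | O=C(CCc1ccc(OCC=C(C)C)cc1O)c1cc(CC=C(C)C)c(O)c(OC(C)(C)C=C)c1 | intermediate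
15 | 1-[3,4-dihydroxy-2,5-bis(3-methylbut-2-enyl)phenyl]-3-[2-hydroxy-4-(3-methylbut-2-enyloxy)phenyl]propan-1-one (ring-B-rearranged ketone) | O=C(CCc1ccc(OCC=C(C)C)cc1O)c1cc(CC=C(C)C)c(O)c(O)c1CC=C(C)C | intermediate
16 | 1-[3,4-dihydroxy-2,5-bis(3-methylbut-2-enyl)phenyl]-3-[2,4-dihydroxy-5-(2-methylbut-3-en-2-yl)phenyl]propan-1-one | O=C(CCc1cc(C(C)(C)C=C)c(O)cc1O)c1cc(CC=C(C)C)c(O)c(O)c1CC=C(C)C | intermediate
17 | rac-4-{3-[3,4-dihydroxy-2,5-bis(3-methylbut-2-enyl)phenyl]-3-hydroxypropyl}-6-(2-methylbut-3-en-2-yl)benzene-1,3-diol | OC(CCc1cc(C(C)(C)C=C)c(O)cc1O)c1cc(CC=C(C)C)c(O)c(O)c1CC=C(C)C | intermediate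
18 | 4-{3-[2,4-dihydroxy-5-(2-methylbut-3-en-2-yl)phenyl]propylidene}-2-hydroxy-3,6-bis(3-methylbut-2-enyl)cyclohexa-2,5-dien-1-one (para-quinone methide) | O=C1C(O)=C(CC=C(C)C)C(=CCCc2cc(C(C)(C)C=C)c(O)cc2O)C=C1CC=C(C)C | intermediate
19 | (2S)-2-[3,4-dihydroxy-2,5-bis(3-methylbut-2-enyl)phenyl]-6-(2-methylbut-3-en-2-yl)chroman-7-ol, that is (2S)-7,3',4'-trihydroxy-6-(1,1-dimethylallyl)-2',5'-diprenylflavan | C=CC(C)(C)c1cc2c(cc1O)O[C@H](c1cc(CC=C(C)C)c(O)c(O)c1CC=C(C)C)CC2 | target

**Step count**
Total step count: 8. Longest linear sequence: 7 steps (1 → 4 → 7 → 12 → 13 → 16 → 17 → 19).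

**Steps most likely to fail**

**Step 8.**
- Stereocontrol is remote, so the ee may be modest.
- The alkyl-substituted quinone methide 18 can tautomerise to the 4-hydroxystyrene, which is a dead end under acid this weak.
- The 2'-prenyl alkene could capture C2 and form an indane.

The fallback keeps the same ring closure but secures the enantiomer by resolution with recycling. It sets out from 17 and comes back at 19. Compound 17 is cyclised with achiral diphenyl hydrogen phosphate (5 mol %, CH2Cl2, rt) to the racemic flavan F1. This is separated by preparative supercritical-fluid chromatography on an amylose tris(3,5-dimethylphenylcarbamate) phase into 19 and the (2R)-enantiomer F2. F2 is re-racemised through the same quinone methide (pH 9 borate buffer/EtOH, 80 °C, Ar) back to F1 and recycled.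

**Step 6.**
- On ring B, an ipso-Claisen dienone could be trapped by the neighbouring 1,1-dimethylallyl ether in an intramolecular Diels–Alder reaction, giving a caged adduct.
- On ring A, the carbon between the two oxygens could be attacked.
- The 1,1-dimethylallyl phenol could rearrange further.

The fallback replaces the tertiary ethers by plain allyl ethers and builds the prenyl groups by metathesis. It sets out from 5 and 10 and comes back at 16.
- Compound 5 is bis-allylated (allyl bromide, K2CO3, acetone) to 1-[3,4-bis(allyloxy)phenyl]ethanone F3.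
- F3 is condensed with 10 under the KOH/EtOH conditions to the enone F4.
- F4 is reduced with the same copper hydride system to the saturated ketone F5.
- F5 is heated in N,N-diethylaniline at 195 °C. Allyl ethers lacking the gem-dimethyl group have no fast Diels–Alder trap and migrate to the free ortho carbons, giving the diallyl tetraphenol ketone F6.
- Cross-metathesis of F6 with 2-methylbut-2-ene (second-generation Grubbs catalyst, CH2Cl2, 40 °C) converts both allyl groups into prenyl groups. The vinyl group on the quaternary carbon is too hindered to react. The product is 16.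

**Step 2.**
- The second etherification takes place next to a bulky tertiary ether.
- Palladium can equilibrate the products to linear prenyl ethers.
- Palladium can also C-allylate the ketone.

The fallback avoids π-allyl chemistry. It sets out from 5 and comes back at 7. Compound 5 is etherified twice with 3-chloro-3-methylbut-1-yne (DBU, CuCl2·2H2O 1 mol %, MeCN, 0 °C) to the bis(1,1-dimethylpropargyl) ether F7. Both alkynes are then semi-hydrogenated (H2 1 atm, Pd/CaCO3 poisoned with Pb(OAc)2, quinoline, EtOAc) to give 7.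

**Further compounds**
F1 | step 8 | racemic 2-[3,4-dihydroxy-2,5-bis(3-methylbut-2-enyl)phenyl]-6-(2-methylbut-3-en-2-yl)chroman-7-ol | C=CC(C)(C)c1cc2c(cc1O)OC(c1cc(CC=C(C)C)c(O)c(O)c1CC=C(C)C)CC2
F2 | step 8 | (2R)-2-[3,4-dihydroxy-2,5-bis(3-methylbut-2-enyl)phenyl]-6-(2-methylbut-3-en-2-yl)chroman-7-ol | C=CC(C)(C)c1cc2c(cc1O)O[C@@H](c1cc(CC=C(C)C)c(O)c(O)c1CC=C(C)C)CC2
F3 | step 6 | 1-[3,4-bis(allyloxy)phenyl]ethanone | CC(=O)c1ccc(OCC=C)c(OCC=C)c1
F4 | step 6 | (E)-1-[3,4-bis(allyloxy)phenyl]-3-[2-hydroxy-4-(3-methylbut-2-enyloxy)phenyl]prop-2-en-1-one | O=C(/C=C/c1ccc(OCC=C(C)C)cc1O)c1ccc(OCC=C)c(OCC=C)c1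
F5 | step 6 | 1-[3,4-bis(allyloxy)phenyl]-3-[2-hydroxy-4-(3-methylbut-2-enyloxy)phenyl]propan-1-one | O=C(CCc1ccc(OCC=C(C)C)cc1O)c1ccc(OCC=C)c(OCC=C)c1
F6 | step 6 | 1-(2,5-diallyl-3,4-dihydroxyphenyl)-3-[2,4-dihydroxy-5-(2-methylbut-3-en-2-yl)phenyl]propan-1-one | O=C(CCc1cc(C(C)(C)C=C)c(O)cc1O)c1cc(CC=C)c(O)c(O)c1CC=C
F7 | step 2 | 1-[3,4-bis(2-methylbut-3-yn-2-yloxy)phenyl]ethanone | CC(=O)c1ccc(OC(C)(C)C#C)c(OC(C)(C)C#C)c1
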